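**Plan**
- Retrosynthesis: both C–Br bonds are cut back to (R)-carbinols (double SN2 inversion). The side-chain chlorohydrin goes back to a chloromethyl ketone, then to a methyl ester plus a CH2Cl carbenoid, and the acetoxy carbinol to a ring ketone.
- The ring is then cut at the CH2–CH(O) bond (aldol) and at the ring C=C (Knoevenagel), giving 2,2-dimethylpropanedial and methyl acetoacetate.
- Forward: the ring C=C is joined first, and the six-membered ring closes in the same flask by the aldol bond between the ring CH2 and the future CHBr carbon. Directed reduction, one-carbon extension, acetylation, ketone reduction and double bromination follow.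
- Enabling feature: the gem-dimethyl quaternary ring carbon sits between the CHBr carbon and the vinylic CH, so the C5 dialdehyde is symmetric and cannot enolise. The ring CH2 flanked by the O- and Br-bearing carbons is a β-hydroxy ketone retron, and the substituted alkene carbon is the central carbon of a 1,3-dicarbonyl.
- Stereochemistry: the ring carbinol (later CHBr) is set by proline in the ring closure and relayed to the acetoxy carbon by hydroxyl-directed anti reduction. The side-chain carbinol is set by Corey–Bakshi–Shibata reduction, and both bromides arise by inversion.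

Key step: step 2

Assumption: the facial sense of the proline ring closure can be established on the first run; the proline enantiomer that furnishes the (4R)-alcohol 5 is the one used.

Step 1
Reactants: 1 2,2-dimethylpropane-1,3-diol
Product: 2 2,2-dimethylpropanedial
Conditions: (COCl)2, DMSO, CH2Cl2, −78 °C; Et3N, −78 °C to rt
Reagents that add atoms: none
Why: Swern oxidation of the two primary hydroxyls; the product has no α-hydrogen, so it cannot enolise or self-condense and is used as a crude solution.

Step 2
Reactants: 2 2,2-dimethylpropanedial; 3 methyl 3-oxobutanoate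
Product: 5 methyl (4R)-4-hydroxy-3,3-dimethyl-6-oxocyclohex-1-ene-1-carboxylate, via Knoevenagel alkylidene keto ester 4 (not isolated)
Conditions: proline (30 mol %, the one enantiomer giving 5), DMSO, 4 Å molecular sieves, rt
Reagents that add atoms: none
Why: Proline first mediates a Knoevenagel condensation (iminium of one formyl group, addition of the enol of 3, loss of the amine) to alkylidene 4, then forms a 2-aminodiene (enamine) with its acetyl group, whose terminal carbon attacks the remaining formyl group to make the CH2–CH(OH) ring bond. The closest known reaction types are the amine-catalysed Knoevenagel condensation and the proline-catalysed intramolecular aldol cyclisation of keto aldehydes (Hajos–Parrish-type enamine catalysis). The six-membered carbocycle closes in the 6-(enolendo)-exo-trig mode. The single new stereocentre, the carbinol carbon, is controlled by the catalyst: the carboxylic acid hydrogen-bonds the formyl oxygen in a chair-like enamine transition state, which with proline of the required handedness should give the (R)-alcohol. The step needs site selectivity, which the gem-dimethyl carbon secures because both formyl groups lack α- and γ-hydrogens and only the ketone methyl can enolise, and it needs the acetyl group cis to the formyl arm, which interconversion of the E and Z isomers of 4 by reversible amine addition provides. Mono-condensation is secured because ring closure is intramolecular and should outrun a second Knoevenagel reaction.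

Step 3
Reactants: 5 methyl (4R)-4-hydroxy-3,3-dimethyl-6-oxocyclohex-1-ene-1-carboxylate
Product: 6 methyl (4R,6R)-4,6-dihydroxy-3,3-dimethylcyclohex-1-ene-1-carboxylate
Conditions: Me4NBH(OAc)3, MeCN/AcOH (1:1), −30 °C
Reagents that add atoms: none
Why: Evans–Saksena hydroxyl-directed reduction: the neopentylic hydroxyl binds boron and delivers hydride through a six-membered transition state to the face of the acid-activated ring ketone on which it sits, so the new carbinol is trans (1,3-anti) to it, while the ester is inert and delivery to the conjugate position is disfavoured because that transition state would place a methyl of the quaternary carbon axial.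

Step 4
Reactants: 6 methyl (4R,6R)-4,6-dihydroxy-3,3-dimethylcyclohex-1-ene-1-carboxylate
Product: 8 2-chloro-1-[(4R,6R)-4,6-dihydroxy-3,3-dimethylcyclohex-1-en-1-yl]ethan-1-one, via trilithium hemiketal adduct 7 (not isolated)
Conditions: ICH2Cl (3 equiv), MeLi·LiBr (5 equiv, slow addition), THF/Et2O, −78 °C; AcOH, −78 °C to rt
Reagents that add atoms: chloroiodomethane, ClCI
Why: Acyl substitution of the methyl ester by chloromethyllithium (made in the flask by iodine–lithium exchange), which should stop at the ketone stage because the tetrahedral adduct 7 is stable at −78 °C and collapses only on acidic quench; the two hydroxyls are masked as lithium alkoxides and the neopentylic β-carbon blocks conjugate addition.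

Step 5
Reactants: 8 2-chloro-1-[(4R,6R)-4,6-dihydroxy-3,3-dimethylcyclohex-1-en-1-yl]ethan-1-one
Product: 9 (1R,5R)-2-(2-chloroacetyl)-5-hydroxy-4,4-dimethylcyclohex-2-en-1-yl acetate
Conditions: AcCl (1.1 equiv), 2,4,6-collidine, CH2Cl2, −78 °C
Reagents that add atoms: acetyl chloride, CC(=O)Cl
Why: Kinetically selective O-acetylation of the allylic ring hydroxyl, the other hydroxyl being neopentylic (next to the quaternary carbon) and much slower, with a hindered base that should neither be alkylated by the chloroketone nor close it to a furanone.

Step 6
Reactants: 9 (1R,5R)-2-(2-chloroacetyl)-5-hydroxy-4,4-dimethylcyclohex-2-en-1-yl acetate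
Product: 10 (1R,5R)-2-[(1R)-2-chloro-1-hydroxyethyl]-5-hydroxy-4,4-dimethylcyclohex-2-en-1-yl acetate
Conditions: (R)-1-methyl-3,3-diphenyltetrahydro-1H,3H-pyrrolo[1,2-c][1,3,2]oxazaborole ((R)-Me-CBS, 20 mol %), catecholborane, toluene, −78 °C; pH 7 buffer work-up
Reagents that add atoms: none
Why: Corey–Bakshi–Shibata reduction under reagent control: the α-branched alkenyl group is the large and CH2Cl the small ketone substituent, so the (R)-catalyst should deliver hydride to the face that gives the (R)-chlorohydrin, and catecholborane at −78 °C should spare acetate, alkene and chloride.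

Step 7
Reactants: 10 (1R,5R)-2-[(1R)-2-chloro-1-hydroxyethyl]-5-hydroxy-4,4-dimethylcyclohex-2-en-1-yl acetate
Product: 11 (1R,5S)-5-bromo-2-[(1S)-1-bromo-2-chloroethyl]-4,4-dimethylcyclohex-2-en-1-yl acetate
Conditions: PPh3 (5 equiv), CBr4 (5 equiv), CH2Cl2, 0 °C then 40 °C
Reagents that add atoms: tetrabromomethane, BrC(Br)(Br)Br
Why: Double Appel reaction: each carbinol is turned into an oxyphosphonium ion and displaced by bromide with inversion (SN2), the allylic side-chain carbinol at 0 °C and the neopentylic ring carbinol on warming, so both (R)-carbinols become (S)-bromides; allylic transposition is blocked because the distal alkene carbon is neopentylic.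

**Compound list**
1 | 2,2-dimethylpropane-1,3-diol (neopentyl glycol) | OCC(C)(C)CO | starting material
2 | 2,2-dimethylpropanedial | O=CC(C)(C)C=O | intermediate
3 | methyl 3-oxobutanoate (methyl acetoacetate) | COC(=O)CC(C)=O | starting material
4 | methyl 2-acetyl-4,4-dimethyl-5-oxopent-2-enoate (interconverting E/Z mixture) | COC(=O)C(=CC(C)(C)C=O)C(C)=O | intermediate (not isolated)
5 | methyl (4R)-4-hydroxy-3,3-dimethyl-6-oxocyclohex-1-ene-1-carboxylate | O=C1C[C@@H](O)C(C)(C)C=C1C(=O)OC | intermediate
6 | methyl (4R,6R)-4,6-dihydroxy-3,3-dimethylcyclohex-1-ene-1-carboxylate | O[C@@H]1C[C@@H](O)C(C)(C)C=C1C(=O)OC | intermediate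
7 | trilithium salt of the tetrahedral adduct of 6 with chloromethyllithium (trilithium hemiketal adduct) | [Li]O[C@@H]1C[C@@H](O[Li])C(C)(C)C=C1C(O[Li])(OC)CCl | intermediate (not isolated)
8 | 2-chloro-1-[(4R,6R)-4,6-dihydroxy-3,3-dimethylcyclohex-1-en-1-yl]ethan-1-one | O[C@@H]1C[C@@H](O)C(C)(C)C=C1C(=O)CCl | intermediate
9 | (1R,5R)-2-(2-chloroacetyl)-5-hydroxy-4,4-dimethylcyclohex-2-en-1-yl acetate | CC(=O)O[C@@H]1C[C@@H](O)C(C)(C)C=C1C(=O)CCl | intermediate
10 | (1R,5R)-2-[(1R)-2-chloro-1-hydroxyethyl]-5-hydroxy-4,4-dimethylcyclohex-2-en-1-yl acetate | CC(=O)O[C@@H]1C[C@@H](O)C(C)(C)C=C1[C@@H](O)CCl | intermediate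
11 | (1R,5S)-5-bromo-2-[(1S)-1-bromo-2-chloroethyl]-4,4-dimethylcyclohex-2-en-1-yl acetate | CC(=O)O[C@@H]1C[C@H](Br)C(C)(C)C=C1[C@H](Br)CCl | target

**Step count and risks**

Total steps: 7. Longest linear sequence: 7 steps (1 to 11); compound 3 enters at step 2.

Steps most likely to fail:

1. Step 2. What may go wrong: poor facial discrimination in the enamine ring closure, a racemic base-catalysed background aldol, or dehydration of the aldol to the cross-conjugated dienone. Fallback, setting out from 2 and 3 and returning at 6: the same domino condensation is run with an achiral amine salt (pyrrolidinium acetate, CH2Cl2, rt) to give racemic methyl 4-hydroxy-3,3-dimethyl-6-oxocyclohex-1-ene-1-carboxylate F1. Directed reduction as in step 3 gives the racemic trans-diol methyl (4R*,6R*)-4,6-dihydroxy-3,3-dimethylcyclohex-1-ene-1-carboxylate F2. Kinetic resolution with Candida antarctica lipase B and vinyl acetate (tert-butyl methyl ether, rt) should, by the empirical rule for lipase acylation of secondary carbinols, acetylate the (6R)-allylic hydroxyl of the (4R,6R)-enantiomer to give methyl (4R,6R)-6-(acetyloxy)-4-hydroxy-3,3-dimethylcyclohex-1-ene-1-carboxylate F3. This is separated from the unreacted (4S,6S)-diol and methanolysed (K2CO3, MeOH, 0 °C) to give 6.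

2. Step 7. What may go wrong: elimination or acetate participation instead of substitution at the neopentylic ring carbinol, and epimerisation of the allylic bromide by bromide exchange while the hindered centre is forced. Fallback, setting out from 10 and returning at 11: the two substitutions are separated so that the allylic bromide is made last and never meets bromide at elevated temperature. Selective silylation of the less hindered side-chain hydroxyl (tert-butyldimethylsilyl chloride, imidazole, DMF, 0 °C) gives (1R,5R)-2-[(1R)-1-{[tert-butyl(dimethyl)silyl]oxy}-2-chloroethyl]-5-hydroxy-4,4-dimethylcyclohex-2-en-1-yl acetate F4. Forcing Appel bromination of the ring carbinol alone (PPh3, CBr4, toluene, 60 °C) gives with inversion (1R,5S)-5-bromo-2-[(1R)-1-{[tert-butyl(dimethyl)silyl]oxy}-2-chloroethyl]-4,4-dimethylcyclohex-2-en-1-yl acetate F5. Desilylation (HF·pyridine, THF, 0 °C) gives (1R,5S)-5-bromo-2-[(1R)-2-chloro-1-hydroxyethyl]-4,4-dimethylcyclohex-2-en-1-yl acetate F6, and a mild Appel reaction (PPh3, CBr4, CH2Cl2, −20 °C) then gives 11.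

3. Step 4. What may go wrong: decomposition of the carbenoid before addition, sluggish attack on the hindered conjugated ester carrying two alkoxides, or over-addition. Fallback, setting out from 6 and returning at 8: the ester is acylated with dimethylsulfoxonium methylide (trimethylsulfoxonium iodide, KOtBu, THF, 60 °C) to give the β-keto sulfoxonium ylide dimethylsulfoxonium 2-[(4R,6R)-4,6-dihydroxy-3,3-dimethylcyclohex-1-en-1-yl]-2-oxoethylide F7. Treatment with anhydrous HCl (THF, 60 °C) protonates the ylide carbon and displaces dimethyl sulfoxide by chloride to give 8.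

**Further compounds**
F1 | step 2 | racemic methyl 4-hydroxy-3,3-dimethyl-6-oxocyclohex-1-ene-1-carboxylate | COC(=O)C1=CC(C)(C)C(O)CC1=O
F2 | step 2 | racemic methyl (4R*,6R*)-4,6-dihydroxy-3,3-dimethylcyclohex-1-ene-1-carboxylate (trans; one enantiomer drawn) | O[C@@H]1C[C@@H](O)C(C)(C)C=C1C(=O)OC
F3 | step 2 | methyl (4R,6R)-6-(acetyloxy)-4-hydroxy-3,3-dimethylcyclohex-1-ene-1-carboxylate | CC(=O)O[C@@H]1C[C@@H](O)C(C)(C)C=C1C(=O)OC
F4 | step 7 | (1R,5R)-2-[(1R)-1-{[tert-butyl(dimethyl)silyl]oxy}-2-chloroethyl]-5-hydroxy-4,4-dimethylcyclohex-2-en-1-yl acetate | CC(=O)O[C@@H]1C[C@@H](O)C(C)(C)C=C1[C@@H](O[Si](C)(C)C(C)(C)C)CCl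
F5 | step 7 | (1R,5S)-5-bromo-2-[(1R)-1-{[tert-butyl(dimethyl)silyl]oxy}-2-chloroethyl]-4,4-dimethylcyclohex-2-en-1-yl acetate | CC(=O)O[C@@H]1C[C@H](Br)C(C)(C)C=C1[C@@H](O[Si](C)(C)C(C)(C)C)CCl
F6 | step 7 | (1R,5S)-5-bromo-2-[(1R)-2-chloro-1-hydroxyethyl]-4,4-dimethylcyclohex-2-en-1-yl acetate | CC(=O)O[C@@H]1C[C@H](Br)C(C)(C)C=C1[C@@H](O)CCl
F7 | step 4 | dimethylsulfoxonium 2-[(4R,6R)-4,6-dihydroxy-3,3-dimethylcyclohex-1-en-1-yl]-2-oxoethylide | O[C@@H]1C[C@@H](O)C(C)(C)C=C1C(=O)C=S(C)(C)=O
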